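The route rests on cutting C4a''–C5'' in the apigenin half (flavone 2). The feature exploited is that rings A and C of flavone 2 form a chromone oxygenated on alternate carbons (C5'', C7'', C8a''), with ring B on C8''. Ring C is therefore carried as a finished 2-aryl-4-pyranone. C5''–C8'' hang from it as a methyl β-keto ester chain whose sp3 carbon C8'' already bears ring B of the complete flavone 1. One base-induced Claisen closure from pyranone C3 (C4a'') onto the ester, then enolisation, creates aromatic ring A, locks the 8''-aryl regiochemistry and converts an unhindered C(sp3)–aryl bond into the crowded C2'–C8'' biaryl bond.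

Key step: step 10

Locants: unprimed = chromone of flavone 1; primed = ring B; double-primed = chromone of flavone 2; triple-primed = its 4-oxygenated phenyl ring.

Assumption: the target SMILES gives no descriptor for the C2'–C8'' axis and holds no stereocentre, so no axial control is attempted.

Design notes:
- (a) The acetic acid arm on C2' is attached only after flavone 1 is closed. An ester-bearing CH2 ortho to the migrating aroyl group would be the most acidic site. It would also be an electrophile six atoms from the diketone carbon.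
- (b) The C8a''–C4a'' bond is made from a silyl dienol ether and an acid chloride. An arylacetic ester would protonate a lithiated diketone dianion instead of acylating it.
- (c) Methyl malonyl chloride is itself a carbon acid, so the acylation at C8'' uses two equivalents of amide base.
- (d) In the key-step precursor every phenol is a benzyl ether, so the C5'' ester meets no oxygen nucleophile. Both ethers fall in the last step.
- (e) The zinc reagent of step 4 is sold as an ether solution.

Step 1
Reactants: 1 1-(2,6-dihydroxy-4-methoxyphenyl)ethanone (2',6'-dihydroxy-4'-methoxyacetophenone)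
Product: 2 1-[2-(benzyloxy)-6-hydroxy-4-methoxyphenyl]ethanone
Conditions: BnBr (1.05 equiv), K2CO3 (1.2 equiv), acetone, reflux
Reagents that add atoms: benzyl bromide, BrCc1ccccc1
Why: Williamson ether synthesis on a symmetrical diol, in which the hydroxyl left after the first alkylation is held in a strong hydrogen bond to the acetyl group, so one equivalent of halide should stop at the monoether.

Step 2
Reactants: 2 1-[2-(benzyloxy)-6-hydroxy-4-methoxyphenyl]ethanone; 3 2-bromo-4-methoxybenzoic acid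
Product: 4 2-acetyl-3-(benzyloxy)-5-methoxyphenyl 2-bromo-4-methoxybenzoate
Conditions: DCC (1.2 equiv), DMAP (0.2 equiv), CH2Cl2, 0 °C to rt
Reagents that add atoms: none
Why: Steglich esterification (carbodiimide activation, acyl transfer through DMAP) is a standard O-acylation of hydrogen-bonded 2-hydroxyacetophenones and leaves the aryl bromide and the benzyl ether alone.

Step 3
Reactants: 4 2-acetyl-3-(benzyloxy)-5-methoxyphenyl 2-bromo-4-methoxybenzoate
Product: 6 5-(benzyloxy)-2-(2-bromo-4-methoxyphenyl)-7-methoxy-4H-chromen-4-one, via 1,3-diketone 5 (not isolated)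
Conditions: KOt-Bu (2.5 equiv), THF, 0 °C to rt; then AcOH (excess), THF distilled off, 110 °C
Reagents that add atoms: none
Why: Baker–Venkataraman acyl migration (the ketone enolate attacks the neighbouring aryl ester) and cyclodehydration of the resulting 2-hydroxyaryl 1,3-diketone in acetate-buffered acetic acid are the classical flavone synthesis, the buffered medium spares the acid-labile 5-benzyl ether, and the aroyl part carries only an inert bromide, so no second acidic or electrophilic site can interfere.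

Step 4
Reactants: 6 5-(benzyloxy)-2-(2-bromo-4-methoxyphenyl)-7-methoxy-4H-chromen-4-one; 7 bromo(2-tert-butoxy-2-oxoethyl)zinc (BrZnCH2CO2t-Bu)
Product: 8 tert-butyl {2-[5-(benzyloxy)-7-methoxy-4-oxo-4H-chromen-2-yl]-5-methoxyphenyl}acetate
Conditions: 7 (1.5 equiv), Pd(dba)2 (5 mol %), XPhos (10 mol %), THF, rt to 50 °C
Reagents that add atoms: none
Why: Palladium-catalysed α-arylation of an ester through its zinc (Reformatsky) enolate, a Negishi-type coupling, forms C2'–C8'' at an unhindered CH2 carbon, and the weakly basic zinc enolate does not attack the chromone.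

Step 5
Reactants: 8 tert-butyl {2-[5-(benzyloxy)-7-methoxy-4-oxo-4H-chromen-2-yl]-5-methoxyphenyl}acetate
Product: 9 {2-[5-(benzyloxy)-7-methoxy-4-oxo-4H-chromen-2-yl]-5-methoxyphenyl}acetic acid
Conditions: TFA–CH2Cl2 1:3, rt
Reagents that add atoms: none
Why: Acidolysis of a tert-butyl ester (E1 loss of 2-methylpropene) proceeds at room temperature, where aryl benzyl ethers, aryl methyl ethers and the chromone are stable.

Step 6
Reactants: 10 1-[4-(benzyloxy)phenyl]ethanone; 11 ethyl acetate
Product: 12 1-[4-(benzyloxy)phenyl]butane-1,3-dione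
Conditions: NaH (2.2 equiv), 11 (3 equiv), THF, reflux; aq. HCl
Reagents that add atoms: none
Why: Crossed Claisen condensation of a methyl ketone enolate with ethyl acetate, driven by formation of the sodium salt of the 1,3-diketone.

Step 7
Reactants: 12 1-[4-(benzyloxy)phenyl]butane-1,3-dione
Product: 13 (1Z)-1-[4-(benzyloxy)phenyl]-1,3-bis(trimethylsilyloxy)buta-1,3-diene
Conditions: Me3SiOTf (2.3 equiv), Et3N (3 equiv), Et2O, 0 °C to rt; used crude
Reagents that add atoms: trimethylsilyl trifluoromethanesulfonate, C[Si](C)(C)OS(=O)(=O)C(F)(F)F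
Why: Double O-silylation of a 1,3-diketone with a silyl triflate and an amine is a known one-step entry to 1,3-bis(silyloxy)buta-1,3-dienes, the neutral equivalents of diketone dianions.

Step 8
Reactants: 9 {2-[5-(benzyloxy)-7-methoxy-4-oxo-4H-chromen-2-yl]-5-methoxyphenyl}acetic acid; 13 (1Z)-1-[4-(benzyloxy)phenyl]-1,3-bis(trimethylsilyloxy)buta-1,3-diene
Product: 16 5-(benzyloxy)-2-[2-({6-[4-(benzyloxy)phenyl]-4-oxo-4H-pyran-2-yl}methyl)-4-methoxyphenyl]-7-methoxy-4H-chromen-4-one, via acid chloride 14 (not isolated), via 1,3,5-triketone 15 (not isolated)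
Conditions: (COCl)2 (1.3 equiv), cat. DMF, CH2Cl2, 0 °C to rt, volatiles removed; 13 (1.5 equiv), CH2Cl2, −78 to 20 °C; then TFA (20 vol %), rt to 40 °C
Reagents that add atoms: oxalyl chloride, O=C(Cl)C(=O)Cl (supplies only the chlorine of intermediate 14; none of its atoms reach 16)
Why: Acylation of a 1,3-bis(silyl enol ether) at its terminal carbon by an acid chloride (Mukaiyama-type, a known route to 1,3,5-tricarbonyl compounds) needs no base and so leaves the acidic benzylic CH2 of 14 untouched, and acid-catalysed cyclodehydration of a 1,3,5-triketone is the classical closure of a 2,6-disubstituted 4-pyranone.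

Step 9
Reactants: 16 5-(benzyloxy)-2-[2-({6-[4-(benzyloxy)phenyl]-4-oxo-4H-pyran-2-yl}methyl)-4-methoxyphenyl]-7-methoxy-4H-chromen-4-one; 17 methyl malonyl chloride (methyl 3-chloro-3-oxopropanoate)
Product: 18 methyl 4-{2-[5-(benzyloxy)-7-methoxy-4-oxo-4H-chromen-2-yl]-5-methoxyphenyl}-4-{6-[4-(benzyloxy)phenyl]-4-oxo-4H-pyran-2-yl}-3-oxobutanoate (racemic at C8'')
Conditions: LiN(SiMe3)2 (2.1 equiv), THF, −78 °C; 17 (1.1 equiv), −78 to −40 °C; AcOH, −78 °C
Reagents that add atoms: none
Why: Vinylogous (side-chain) deprotonation of the 2-benzyl-4-pyranone and C-acylation of the extended lithium enolate at the exocyclic carbon follow the known side-chain acylation of 2-alkyl-4-pyranones, the silylamide is too weak to metalate the vinylic C–H bonds of chromone or pyranone, and its second equivalent takes up the proton that the acid chloride or the product gives up, so no lithiated 16 is spent as a base.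

Step 10
Reactants: 18 methyl 4-{2-[5-(benzyloxy)-7-methoxy-4-oxo-4H-chromen-2-yl]-5-methoxyphenyl}-4-{6-[4-(benzyloxy)phenyl]-4-oxo-4H-pyran-2-yl}-3-oxobutanoate
Product: 19 5-(benzyloxy)-2-(2-{2-[4-(benzyloxy)phenyl]-5,7-dihydroxy-4-oxo-4H-chromen-8-yl}-4-methoxyphenyl)-7-methoxy-4H-chromen-4-one (5,4'''-di-O-benzyl ether of the target)
Conditions: DBU (4 equiv), 4 Å molecular sieves, dry MeCN, 25 to 70 °C; aq. citric acid
Reagents that add atoms: none
Why: Proposed new method: DBU removes the C8'' proton (benzylic, α to the C7'' ketone and γ to the pyranone carbonyl C4''), the delocalised dienolate carries charge on C4a'' (C3 of the pyranone), and this carbon adds to the ester carbonyl C5''; loss of methoxide, loss of the C4a'' proton and enolisation at C5'' and C7'' then give the aromatic ring A. The closest known reaction type is the biomimetic Claisen folding of 3,5,7-triketo esters to acylphloroglucinols, where a stabilised 1,3-dicarbonyl carbanion likewise attacks a β-keto ester carbonyl; what has not been shown is C3 of an intact 4-pyranone in the role of that carbanion. Ring A closes in the 6-(enolexo)-exo-trig mode, the forming ring holding C4a'', C5'', C6'', C7'', C8'' and C8a''. No stereocentre is created: racemic C8'' becomes sp2 and only the uncontrolled C2'–C8'' axis remains. The step needs C-acylation at C4a'' with the O1''–C8a'' and O1''–C2'' bonds intact, and the substrate secures this because the carbonyl carbons C2'', C4'' and C8a'' are tied up in the pyranone, which leaves one six-membered folding and excludes a 6''-aryl isomer, while the benzyl ethers remove every oxygen nucleophile. The enolate at C6'' equilibrates with the productive C8'' anion and irreversible aromatisation drains the equilibrium, and the amidine base, the aprotic solvent and the sieves (which bind methanol) hold back pyranone opening, retro-Claisen loss of the malonyl unit and conjugate addition to C2 of the electron-rich flavone 1.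

Step 11
Reactants: 19 5-(benzyloxy)-2-(2-{2-[4-(benzyloxy)phenyl]-5,7-dihydroxy-4-oxo-4H-chromen-8-yl}-4-methoxyphenyl)-7-methoxy-4H-chromen-4-one
Product: 20 5-hydroxy-2-{2-[5,7-dihydroxy-2-(4-hydroxyphenyl)-4-oxo-4H-chromen-8-yl]-4-methoxyphenyl}-7-methoxy-4H-chromen-4-one (CNP0329977.0)
Conditions: H2 (1 atm), 10% Pd/C, THF–MeOH 1:1, rt
Reagents that add atoms: none
Why: Catalytic hydrogenolysis cleaves both aryl benzyl ethers, while the chromone C2=C3 bonds, the aryl methyl ethers and the phenols are stable under one atmosphere of hydrogen at room temperature.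

Compound list
1 | 1-(2,6-dihydroxy-4-methoxyphenyl)ethanone | CC(=O)c1c(O)cc(OC)cc1O | starting material
2 | 1-[2-(benzyloxy)-6-hydroxy-4-methoxyphenyl]ethanone | CC(=O)c1c(O)cc(OC)cc1OCc1ccccc1 | intermediate
3 | 2-bromo-4-methoxybenzoic acid | COc1ccc(C(=O)O)c(Br)c1 | starting material
4 | 2-acetyl-3-(benzyloxy)-5-methoxyphenyl 2-bromo-4-methoxybenzoate | COc1ccc(C(=O)Oc2cc(OC)cc(OCc3ccccc3)c2C(C)=O)c(Br)c1 | intermediate
5 | 1-[2-(benzyloxy)-6-hydroxy-4-methoxyphenyl]-3-(2-bromo-4-methoxyphenyl)propane-1,3-dione | COc1ccc(C(=O)CC(=O)c2c(O)cc(OC)cc2OCc2ccccc2)c(Br)c1 | intermediate (not isolated)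
6 | 5-(benzyloxy)-2-(2-bromo-4-methoxyphenyl)-7-methoxy-4H-chromen-4-one | COc1ccc(-c2cc(=O)c3c(OCc4ccccc4)cc(OC)cc3o2)c(Br)c1 | intermediate
7 | bromo(2-tert-butoxy-2-oxoethyl)zinc | CC(C)(C)OC(=O)C[Zn]Br | starting material
8 | tert-butyl {2-[5-(benzyloxy)-7-methoxy-4-oxo-4H-chromen-2-yl]-5-methoxyphenyl}acetate | CC(C)(C)OC(=O)Cc1cc(OC)ccc1-c1cc(=O)c2c(OCc3ccccc3)cc(OC)cc2o1 | intermediate
9 | {2-[5-(benzyloxy)-7-methoxy-4-oxo-4H-chromen-2-yl]-5-methoxyphenyl}acetic acid | OC(=O)Cc1cc(OC)ccc1-c1cc(=O)c2c(OCc3ccccc3)cc(OC)cc2o1 | intermediate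
10 | 1-[4-(benzyloxy)phenyl]ethanone | CC(=O)c1ccc(OCc2ccccc2)cc1 | starting material
11 | ethyl acetate | CCOC(C)=O | starting material
12 | 1-[4-(benzyloxy)phenyl]butane-1,3-dione | CC(=O)CC(=O)c1ccc(OCc2ccccc2)cc1 | intermediate
13 | (1Z)-1-[4-(benzyloxy)phenyl]-1,3-bis(trimethylsilyloxy)buta-1,3-diene | C=C(O[Si](C)(C)C)/C=C(\O[Si](C)(C)C)c1ccc(OCc2ccccc2)cc1 | intermediate
14 | {2-[5-(benzyloxy)-7-methoxy-4-oxo-4H-chromen-2-yl]-5-methoxyphenyl}acetyl chloride | O=C(Cl)Cc1cc(OC)ccc1-c1cc(=O)c2c(OCc3ccccc3)cc(OC)cc2o1 | intermediate (not isolated)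
15 | 1-[4-(benzyloxy)phenyl]-6-{2-[5-(benzyloxy)-7-methoxy-4-oxo-4H-chromen-2-yl]-5-methoxyphenyl}hexane-1,3,5-trione | COc1ccc(-c2cc(=O)c3c(OCc4ccccc4)cc(OC)cc3o2)c(CC(=O)CC(=O)CC(=O)c2ccc(OCc3ccccc3)cc2)c1 | intermediate (not isolated)
16 | 5-(benzyloxy)-2-[2-({6-[4-(benzyloxy)phenyl]-4-oxo-4H-pyran-2-yl}methyl)-4-methoxyphenyl]-7-methoxy-4H-chromen-4-one | COc1ccc(-c2cc(=O)c3c(OCc4ccccc4)cc(OC)cc3o2)c(Cc2cc(=O)cc(-c3ccc(OCc4ccccc4)cc3)o2)c1 | intermediate
17 | methyl 3-chloro-3-oxopropanoate (methyl malonyl chloride) | COC(=O)CC(=O)Cl | starting material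
18 | methyl 4-{2-[5-(benzyloxy)-7-methoxy-4-oxo-4H-chromen-2-yl]-5-methoxyphenyl}-4-{6-[4-(benzyloxy)phenyl]-4-oxo-4H-pyran-2-yl}-3-oxobutanoate, racemic | COC(=O)CC(=O)C(c1cc(=O)cc(-c2ccc(OCc3ccccc3)cc2)o1)c1cc(OC)ccc1-c1cc(=O)c2c(OCc3ccccc3)cc(OC)cc2o1 | intermediate
19 | 5-(benzyloxy)-2-(2-{2-[4-(benzyloxy)phenyl]-5,7-dihydroxy-4-oxo-4H-chromen-8-yl}-4-methoxyphenyl)-7-methoxy-4H-chromen-4-one | COc1ccc(-c2cc(=O)c3c(OCc4ccccc4)cc(OC)cc3o2)c(-c2c(O)cc(O)c3c(=O)cc(-c4ccc(OCc5ccccc5)cc4)oc23)c1 | intermediate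
20 | 5-hydroxy-2-{2-[5,7-dihydroxy-2-(4-hydroxyphenyl)-4-oxo-4H-chromen-8-yl]-4-methoxyphenyl}-7-methoxy-4H-chromen-4-one | COc1ccc(-c2cc(=O)c3c(O)cc(OC)cc3o2)c(-c2c(O)cc(O)c3c(=O)cc(-c4ccc(O)cc4)oc23)c1 | target

Total step count: 11. Longest linear sequence: 9 steps (steps 1–5 and 8–11; 1 → 2 → 4 → 6 → 8 → 9 → 16 → 18 → 19 → 20).

Steps most likely to fail

1) Step 10 (key step).
- What may go wrong: The strongly delocalised anion may be too unreactive towards a methyl ester. The pyranone may be opened by methanol or traces of water. The malonyl unit may be lost by retro-Claisen cleavage. C6'' or C4a'' may add in conjugate fashion to C2 of flavone 1 and open that chromone.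
- Fallback (known chemistry): it sets out from 6 and comes back at 20. Miyaura borylation of 6 (B2pin2, PdCl2(dppf), KOAc, dioxane, 90 °C) should give the 2'-pinacolboronate of flavone 1 F1. Commercial apigenin is perbenzylated (BnBr, K2CO3, DMF, 80 °C) to 5,7,4'-tri-O-benzylapigenin F2. Iodination of F2 (I2, CF3CO2Ag, CH2Cl2) goes to C8 in fully alkylated 5,7-dioxygenated flavones and should give the 8-iodide F3. Suzuki–Miyaura coupling of F1 and F3 (Pd(OAc)2, SPhos, K3PO4, toluene–water, 100 °C) makes C2'–C8'' directly as a tri-ortho-substituted biaryl, the tetrabenzyl ether of the target F4. Hydrogenolysis under the conditions of step 11 then leads to 20.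

2) Step 9.
- What may go wrong: Proton transfer from the acid chloride may quench the lithiated pyranone. The acylating agent may self-condense. Acylation may occur at the C4'' oxygen. Ring closure may start uncontrolled on warming.
- Fallback: it sets out from 16 and comes back at 18, and it builds the chain from two other bonds. The same lithium dienolate is trapped with CO2, which cannot be enolised, and cold aqueous citric acid frees the aryl(pyranonyl)acetic acid F5. CDI in THF at 0 °C turns it into the acyl imidazolide F6. A decarboxylative Claisen condensation of the Masamune–Brooks type (KO2CCH2CO2Me, MgCl2, Et3N, MeCN–THF, rt to 40 °C) forms C7''–C6'' and gives 18 after acidic work-up.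

3) Step 8.
- What may go wrong: Diene 13 may be desilylated before it reacts. Acylation by the hindered arylacetyl chloride may be sluggish. The acid chloride may acylate itself at C3 of flavone 1.
- Fallback: it sets out from 9 and 10 and comes back at 16, and it closes the pyranone by cycloaddition. Acid 9 is condensed with Meldrum's acid (DCC, DMAP, CH2Cl2) to the acyl Meldrum's acid F7. In refluxing toluene–acetone F7 loses CO2 and gives the 6-substituted 2,2-dimethyl-1,3-dioxin-4-one F8. Ketone 10 is converted into its trimethylsilyl enol ether F9 (Me3SiOTf, Et3N, CH2Cl2, 0 °C). Thermolysis of F8 in toluene at 110 °C releases acetone and the acylketene F10. An excess of F9 intercepts F10 in a hetero-Diels–Alder reaction to give the 2-silyloxy-2,3-dihydropyran-4-one F11. TFA in CH2Cl2 then eliminates silanol and gives 16.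

Further compounds
F1 | step 10 | 5-(benzyloxy)-7-methoxy-2-[4-methoxy-2-(4,4,5,5-tetramethyl-1,3,2-dioxaborolan-2-yl)phenyl]-4H-chromen-4-one | COc1ccc(-c2cc(=O)c3c(OCc4ccccc4)cc(OC)cc3o2)c(B2OC(C)(C)C(C)(C)O2)c1
F2 | step 10 | 5,7-bis(benzyloxy)-2-[4-(benzyloxy)phenyl]-4H-chromen-4-one | O=c1cc(-c2ccc(OCc3ccccc3)cc2)oc2cc(OCc3ccccc3)cc(OCc3ccccc3)c12
F3 | step 10 | 5,7-bis(benzyloxy)-2-[4-(benzyloxy)phenyl]-8-iodo-4H-chromen-4-one | O=c1cc(-c2ccc(OCc3ccccc3)cc2)oc2c(I)c(OCc3ccccc3)cc(OCc3ccccc3)c12
F4 | step 10 | 5-(benzyloxy)-2-(2-{5,7-bis(benzyloxy)-2-[4-(benzyloxy)phenyl]-4-oxo-4H-chromen-8-yl}-4-methoxyphenyl)-7-methoxy-4H-chromen-4-one | COc1ccc(-c2cc(=O)c3c(OCc4ccccc4)cc(OC)cc3o2)c(-c2c(OCc3ccccc3)cc(OCc3ccccc3)c3c(=O)cc(-c4ccc(OCc5ccccc5)cc4)oc23)c1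
F5 | step 9 | {2-[5-(benzyloxy)-7-methoxy-4-oxo-4H-chromen-2-yl]-5-methoxyphenyl}{6-[4-(benzyloxy)phenyl]-4-oxo-4H-pyran-2-yl}acetic acid, racemic | OC(=O)C(c1cc(=O)cc(-c2ccc(OCc3ccccc3)cc2)o1)c1cc(OC)ccc1-c1cc(=O)c2c(OCc3ccccc3)cc(OC)cc2o1
F6 | step 9 | imidazolide of F5, racemic | O=C(n1ccnc1)C(c1cc(=O)cc(-c2ccc(OCc3ccccc3)cc2)o1)c1cc(OC)ccc1-c1cc(=O)c2c(OCc3ccccc3)cc(OC)cc2o1
F7 | step 8 | 5-(2-{2-[5-(benzyloxy)-7-methoxy-4-oxo-4H-chromen-2-yl]-5-methoxyphenyl}-1-hydroxyethylidene)-2,2-dimethyl-1,3-dioxane-4,6-dione | CC1(C)OC(=O)C(=C(O)Cc2cc(OC)ccc2-c2cc(=O)c3c(OCc4ccccc4)cc(OC)cc3o2)C(=O)O1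
F8 | step 8 | 6-{2-[5-(benzyloxy)-7-methoxy-4-oxo-4H-chromen-2-yl]-5-methoxybenzyl}-2,2-dimethyl-4H-1,3-dioxin-4-one | CC1(C)OC(=O)C=C(Cc2cc(OC)ccc2-c2cc(=O)c3c(OCc4ccccc4)cc(OC)cc3o2)O1
F9 | step 8 | {1-[4-(benzyloxy)phenyl]ethenyloxy}trimethylsilane | C=C(O[Si](C)(C)C)c1ccc(OCc2ccccc2)cc1
F10 | step 8 | 4-{2-[5-(benzyloxy)-7-methoxy-4-oxo-4H-chromen-2-yl]-5-methoxyphenyl}but-1-ene-1,3-dione (acylketene) | O=C=CC(=O)Cc1cc(OC)ccc1-c1cc(=O)c2c(OCc3ccccc3)cc(OC)cc2o1
F11 | step 8 | 5-(benzyloxy)-2-[2-({2-[4-(benzyloxy)phenyl]-4-oxo-2-(trimethylsilyloxy)-3,4-dihydro-2H-pyran-6-yl}methyl)-4-methoxyphenyl]-7-methoxy-4H-chromen-4-one, racemic | C[Si](C)(C)OC1(c2ccc(OCc3ccccc3)cc2)CC(=O)C=C(Cc2cc(OC)ccc2-c2cc(=O)c3c(OCc4ccccc4)cc(OC)cc3o2)O1
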